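## The problem

The target, compound 15, is a diaryl ether of two fully substituted benzene rings. Ring A carries a methyl ester, two methyls, two hydroxyls and the ether oxygen. Ring B carries a free carboxylic acid, a methyl, a chlorine, a hydroxyl, a formyl group and the ether oxygen. The ether oxygen is flanked by two ortho substituents on each ring (methyl and hydroxyl on ring A, carboxyl and formyl on ring B), so coupling two finished arenes through a C–O bond is unattractive. There is no stereocentre; the difficulties are regiochemical placement of twelve substituents and chemoselectivity.

Two carboxyl groups must be told apart, a methyl ester on ring A and a free acid on ring B, and both are doubly ortho-substituted, so selective hydrolysis cannot be relied on. The salicylaldehyde unit of ring B will not survive enolate chemistry. The electron-rich 2,6-disubstituted benzoic acid is prone to acid-induced decarboxylation. Its carboxyl also lies across the ether from a ring A hydroxyl, so any activation of the acid invites closure to the seven-membered depsidone lactone.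

Ring B is recognisably orsellinic acid with chlorine and formyl added and its 2-hydroxyl turned into the ether. The feature that opens the key step lies in ring A. Its ether carbon, the adjacent hydroxyl carbon and the next methyl-bearing carbon with its methyl are the four carbons of a 1-aryloxybutan-2-one. The remaining methyl-bearing carbon, the ester-bearing carbon and the second hydroxyl carbon are an acetylmalonate at the oxidation level of its enol ether.

## Retrosynthesis

**15 from 14.** The last disconnection cuts the O–CH3 bond of a ring B methyl ether ortho to the formyl group and the O–CH2Ph bond of a ring B benzyl ester, leading back to 14. Both bonds fall to BCl3, the first through chelation to the aldehyde and the second by alkyl–oxygen cleavage. The salicylaldehyde and the free acid therefore appear only in the final operation. The forward step must leave the ring A methyl ester and the diaryl ether alone.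

**14 from 13.** The C–CHO bond on ring B is cut next. The formyl group cannot be present earlier, because an aldehyde ortho to an aryloxymethyl ketone condenses to a benzofuran under the base of the ring-forming step. Compound 13 has exactly one aromatic hydrogen, so the site is not in question. The forward reaction needs an electrophile strong enough for a position between two oxygens on a ring that also bears chlorine and an ester.

**13 from 12.** The benzyl ester is traced to free acid 12. This extra step is accepted because the formylating agent for ethers also turns free carboxylic acids into acid chlorides, and here the acid chloride would sit next to a ring A hydroxyl. Benzyl is chosen because it leaves in the same BCl3 operation that frees the phenol. The forward step must alkylate the carboxylate and not the two phenols.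

**12 from 7 and 10.** Ring A is opened at two C–C bonds: between the ether carbon and the methyl-bearing carbon next to the ester, and between the other methyl-bearing carbon and the hydroxyl carbon next to the ester. This gives ketone acid 7 and alkylidenemalonate 10. Cutting the diaryl ether C–O bond instead would require coupling a hexasubstituted phenol with a pentasubstituted aryl halide. The chosen cut turns that bond into an alkyl aryl ether made by substitution at an sp3 carbon. It also delivers ring A with both hydroxyls free and its ester already different from the ring B carboxyl. The precursors are a pentasubstituted benzene and a three-carbon malonate derivative. The forward reaction must add the enolate of the aryloxy-bearing carbon to 10 and then acylate the ethyl-side carbon, on carbon and not on oxygen.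

**10 from 8 and 9.** The alkylidenemalonate is cut at its C=C bond into dimethyl malonate 8 and trimethyl orthoacetate 9, both bulk chemicals. The forward step is a condensation with removal of methanol.

**7 from 6, and 6 from 4 and 5.** The acid 7 comes from its tert-butyl ester 6, and the O–CH2 bond of 6 is cut to phenol 4 and 1-bromobutan-2-one 5. The acid is masked during the alkylation because a free carboxylate would compete as a nucleophile. The mask is tert-butyl because this hindered, poorly electrophilic ester resists attack by the new ketone's α-carbon under carbonate and is removed without base. The forward alkylation must take place on a hindered, hydrogen-bonded phenol.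

**4 from 3, 3 from 2, 2 from 1.** The C–Cl bond of 4 is cut to give 3, the methyl ether O–CH3 bond of 3 is cut to give 2, and the ester of 2 is traced to orsellinic acid 1. Buying the ring B carbon skeleton leaves only three functional-group steps. The forward steps rely on the chelated 2-hydroxyl staying inert to methylation, and on chlorination para to that hydroxyl in preference to the position between the two oxygens.

## Roads not taken

**Alternative 1:** This plan builds ring B instead of ring A. It cuts the bond between the ring B ether carbon and the neighbouring unsubstituted carbon, and the bond between the carboxyl-bearing and methyl-bearing carbons.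

- **Forward key step.** A preformed ring A phenol, methyl 3-hydroxy-4,6-dimethoxy-2,5-dimethylbenzoate A1, would be converted into the aryloxypropiolate A2 and heated with 4-methoxy-6-methyl-2-pyrone A3. Diels–Alder addition across pyrone carbons 3 and 6 and loss of CO2 would give diaryl ether A4.
- **Merits.** The key step is neutral and pericyclic, and its regiochemistry is polarity-matched: the nucleophilic carbon 3 of A3 meets the β-carbon of the ynoate. The two carboxyl groups are orthogonal from the start, tert-butyl on ring B and methyl on ring A.
- **Weak points.** A1 is itself a hexasubstituted benzene needing its own multistep synthesis. The aryloxy donor makes A2 a push-pull alkyne and a poor dienophile for a diene that already demands high temperature. A4 still lacks chlorine and formyl, and has two ring B hydrogens between which chlorination must choose. Three methyl ethers must finally be cleaved beside a methyl ester, and the ring A ether between the ether oxygen and a methyl has no neighbouring carbonyl to direct the cleavage.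
- **Comparison.** Alternative 1 is better in avoiding enolate site selectivity and in needing no change of carboxyl protection. Against that, the chosen plan makes ring A in one step with free hydroxyls, and introduces chlorine on a simple orsellinate where the directing effects are understood.

**Alternative 2:** This plan cuts the same two ring B bonds but ties the partners together through a but-2-ynoate ester on the neighbouring ring A oxygen.

- **Forward key step.** Heating the tethered precursor A5 would give an intramolecular Diels–Alder reaction between the 3-chloro-4-methoxy-2-pyron-6-yl ether and the ynoate. Loss of CO2 would then give depsidone A6, with ring B and the seven-membered lactone formed together.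
- **Merits.** The tether fixes the regiochemistry. Chlorine arrives on the pyrone. The lactone of A6 protects the ring B carboxyl and the adjacent ring A oxygen mutually, which is exactly the protection the chosen plan has to add as a benzyl ester.
- **Weak points.** A 6-aryloxy-2-pyrone of a crowded catechol monoester is not an obvious compound to make. The ester in the tether prefers a conformation that keeps the alkyne away from the diene. The aryl but-2-ynoate is an acyl donor at the temperatures needed. The ring A portion of A5 is again a hexasubstituted arene made separately.
- **Comparison.** After A6 the route still needs formylation, two demethylations and a lactone hydrolysis that spares the methyl ester. Alternative 2 is the longest of the four plans, and its only clear advantage over the chosen plan is the built-in protection of the acid.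

**Alternative 3:** This plan builds ring B by a Danheiser benzannulation.

- **Forward key step.** Wolff rearrangement of the chlorovinyl diazo ketoester A7 would give a vinylketene. This would add to the ethynyl ether A8 of ring A by (2+2) cycloaddition, four-electron ring opening and six-electron closure, giving phenol A9.
- **Merits.** The sequence is regiospecific and places hydroxyl, ether, ester, methyl and chlorine on ring B in one operation. A9 has a free ring B phenol next to the only ring hydrogen, so the formyl group could be introduced by phenol-directed ortho-formylation. That is a stronger reaction than the ether formylation in the chosen plan, and is a real advantage.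
- **Weak points.** A8 must be made from the crowded phenol A1, normally through a dichlorovinyl ether and an organolithium elimination that the ring A methyl ester is unlikely to tolerate. Aryl ethynyl ethers are fragile. The chlorovinyl ketene can lose HCl. Ring A again arrives as two methyl ethers, one of which cannot be removed by chelation control.
- **Comparison.** Against the better formylation in alternative 3, the chosen plan buys ring B, makes ring A in one step from two simple components, and never has to deprotect a ring A oxygen.

Key step: step 7

Remark: the target has no stereocentre, and rotation about the ether bonds is taken as fast, so no stereodescriptor is needed. Adduct 11 and the fallback alcohol F4 are racemic.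

## Route

Step 1
Reactants: 1 orsellinic acid (2,4-dihydroxy-6-methylbenzoic acid)
Product: 2 tert-butyl 2,4-dihydroxy-6-methylbenzoate
Conditions: tert-butyl 2,2,2-trichloroacetimidate (2.5 equiv), THF–cyclohexane, rt
Reagents that add atoms: tert-butyl 2,2,2-trichloroacetimidate, CC(C)(C)OC(=N)C(Cl)(Cl)Cl
Why: Imidate esterification: the carboxylic acid protonates the imidate and the carboxylate captures the tert-butyl cation at room temperature, avoiding the heat and mineral acid that decarboxylate orsellinic acid; the phenols need a Lewis acid to react and stay free.

Step 2
Reactants: 2 tert-butyl 2,4-dihydroxy-6-methylbenzoate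
Product: 3 tert-butyl 2-hydroxy-4-methoxy-6-methylbenzoate
Conditions: MeI (1.1 equiv), K2CO3, acetone, rt to 40 °C
Reagents that add atoms: iodomethane, CI
Why: Williamson methylation; the 2-hydroxyl is held in a hydrogen bond to the ester carbonyl, so with one equivalent of MeI only the 4-hydroxyl para to the ester is alkylated, as is usual for orsellinate esters.

Step 3
Reactants: 3 tert-butyl 2-hydroxy-4-methoxy-6-methylbenzoate
Product: 4 tert-butyl 3-chloro-6-hydroxy-4-methoxy-2-methylbenzoate
Conditions: NCS (1.05 equiv), MeCN, 0 °C to rt
Reagents that add atoms: N-chlorosuccinimide, O=C1CCC(=O)N1Cl
Why: Electrophilic aromatic chlorination at the position para to the free hydroxyl and ortho to the methoxy group, the usual site of halogenation in orsellinate ethers; NCS keeps the medium free of HCl so the tert-butyl ester is not cleaved.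

Step 4
Reactants: 4 tert-butyl 3-chloro-6-hydroxy-4-methoxy-2-methylbenzoate; 5 1-bromobutan-2-one
Product: 6 tert-butyl 3-chloro-4-methoxy-2-methyl-6-(2-oxobutoxy)benzoate
Conditions: K2CO3, cat. KI, acetone, 50 °C
Reagents that add atoms: none
Why: Williamson ether synthesis by SN2 at the primary α-bromo ketone carbon, which makes the future diaryl ether C–O bond at an sp3 carbon; the hindered tert-butyl ester is too poor an acylating agent for the new α-carbon to close onto it under carbonate.

Step 5
Reactants: 6 tert-butyl 3-chloro-4-methoxy-2-methyl-6-(2-oxobutoxy)benzoate
Product: 7 3-chloro-4-methoxy-2-methyl-6-(2-oxobutoxy)benzoic acid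
Conditions: CF3CO2H–CH2Cl2 (1:4), 0 °C
Reagents that add atoms: none
Why: Acidolysis of the tert-butyl ester through the tert-butyl cation; ketone, aryl chloride and ethers are inert, and the low temperature limits protodecarboxylation of the electron-rich acid.

Step 6
Reactants: 8 dimethyl malonate; 9 trimethyl orthoacetate
Product: 10 dimethyl 2-(1-methoxyethylidene)propanedioate
Conditions: Ac2O, cat. ZnCl2, 120 °C, volatiles distilled off
Reagents that add atoms: none
Why: Claisen-type condensation of an active methylene compound with an orthoester, as used for alkoxymethylenemalonates; acetic anhydride removes the methanol and drives the elimination to the enol ether.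

Step 7
Reactants: 7 3-chloro-4-methoxy-2-methyl-6-(2-oxobutoxy)benzoic acid; 10 dimethyl 2-(1-methoxyethylidene)propanedioate
Product: 12 3-chloro-6-[2,4-dihydroxy-5-(methoxycarbonyl)-3,6-dimethylphenoxy]-4-methoxy-2-methylbenzoic acid, via alkylidenemalonate adduct 11 (not isolated)
Conditions: NaOMe (5 equiv), MeOH, 0 °C to reflux; then 1 M HCl
Reagents that add atoms: none
Why: Excess NaOMe first turns 7 into its carboxylate, which cannot act as an acylating agent, so closure of the ketone α-carbon onto the ring B carboxyl to a benzofuranone is shut off. Reversible enolisation favours the aryloxy-bearing α-carbon, which is acidified by the oxygen, and this enolate adds to the methoxy-bearing carbon of 10 and expels methoxide (nucleophilic vinylic substitution by addition-elimination) to give adduct 11. In 11 one of the two ester groups is necessarily cis to the ketone arm on the new tetrasubstituted alkene, so the enolate of the ethyl-side carbon can attack it in a 6-(enolendo)-exo-trig Dieckmann closure, the only ring closed; loss of methoxide and two enolisations then give the resorcinol as its phenoxide. Attack through oxygen would give a 2-pyranone, but methoxide reopens that lactone while the aromatic phenoxide is not reopened, so the equilibrating medium drains material into 12; all ester and leaving groups are methoxy, so the medium cannot scramble them. The closest known reaction type is the base-mediated (3+3) cyclocondensation of ketone or 1,3-dicarbonyl enolates with alkoxyalkylidenemalonates, which gives resorcylates or, with simple ketones, 2-pyranones. No stereocentre is formed, and the one in 11 is lost on aromatisation. The step needs site selectivity between the two α-carbons and carbon over oxygen acylation; the aryloxy group secures the first and the irreversible aromatisation under equilibrating methoxide the second.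

Step 8
Reactants: 12 3-chloro-6-[2,4-dihydroxy-5-(methoxycarbonyl)-3,6-dimethylphenoxy]-4-methoxy-2-methylbenzoic acid
Product: 13 benzyl 3-chloro-6-[2,4-dihydroxy-5-(methoxycarbonyl)-3,6-dimethylphenoxy]-4-methoxy-2-methylbenzoate
Conditions: BnBr (1.1 equiv), KHCO3, DMF, rt
Reagents that add atoms: benzyl bromide, BrCc1ccccc1
Why: Carboxylate O-alkylation; hydrogen carbonate deprotonates the carboxylic acid but not the phenols, so only the ester forms, and it prevents the next step from converting the acid into an acid chloride that would lactonise onto the neighbouring ring A hydroxyl.

Step 9
Reactants: 13 benzyl 3-chloro-6-[2,4-dihydroxy-5-(methoxycarbonyl)-3,6-dimethylphenoxy]-4-methoxy-2-methylbenzoate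
Product: 14 benzyl 3-chloro-6-[2,4-dihydroxy-5-(methoxycarbonyl)-3,6-dimethylphenoxy]-5-formyl-4-methoxy-2-methylbenzoate
Conditions: Cl2CHOMe (3 equiv), TiCl4 (5 equiv), CH2Cl2, −20 to 0 °C; then ice-cold 1 M HCl
Reagents that add atoms: dichloromethyl methyl ether, COC(Cl)Cl; water, O
Why: Rieche formylation (Friedel–Crafts reaction of the TiCl4-activated dichloromethyl ether); the only aromatic hydrogen in 13 lies on ring B between the methoxy and aryloxy groups, which both activate it, so the site is fixed; any aryl formates on ring A are hydrolysed in the work-up.

Step 10
Reactants: 14 benzyl 3-chloro-6-[2,4-dihydroxy-5-(methoxycarbonyl)-3,6-dimethylphenoxy]-5-formyl-4-methoxy-2-methylbenzoate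
Product: 15 3-chloro-6-[2,4-dihydroxy-5-(methoxycarbonyl)-3,6-dimethylphenoxy]-5-formyl-4-hydroxy-2-methylbenzoic acid
Conditions: BCl3 (6 equiv), CH2Cl2, −78 to 0 °C; then H2O
Reagents that add atoms: none
Why: Chelation-directed ether cleavage: BCl3 bridges the aldehyde oxygen and the ortho methoxy group and chloride removes the methyl, and on warming the benzyl ester undergoes alkyl–oxygen cleavage to benzyl chloride; the methyl ester and diaryl ether have no such pathway at this temperature, and no free ring position remains to be benzylated.

## Compound list

1 | orsellinic acid (2,4-dihydroxy-6-methylbenzoic acid) | Cc1cc(O)cc(O)c1C(=O)O | starting material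
2 | tert-butyl 2,4-dihydroxy-6-methylbenzoate | Cc1cc(O)cc(O)c1C(=O)OC(C)(C)C | intermediate
3 | tert-butyl 2-hydroxy-4-methoxy-6-methylbenzoate | COc1cc(C)c(C(=O)OC(C)(C)C)c(O)c1 | intermediate
4 | tert-butyl 3-chloro-6-hydroxy-4-methoxy-2-methylbenzoate | COc1cc(O)c(C(=O)OC(C)(C)C)c(C)c1Cl | intermediate
5 | 1-bromobutan-2-one | CCC(=O)CBr | starting material
6 | tert-butyl 3-chloro-4-methoxy-2-methyl-6-(2-oxobutoxy)benzoate | CCC(=O)COc1cc(OC)c(Cl)c(C)c1C(=O)OC(C)(C)C | intermediate
7 | 3-chloro-4-methoxy-2-methyl-6-(2-oxobutoxy)benzoic acid | CCC(=O)COc1cc(OC)c(Cl)c(C)c1C(=O)O | intermediate
8 | dimethyl malonate | COC(=O)CC(=O)OC | starting material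
9 | trimethyl orthoacetate | CC(OC)(OC)OC | starting material
10 | dimethyl 2-(1-methoxyethylidene)propanedioate | COC(C)=C(C(=O)OC)C(=O)OC | intermediate
11 | dimethyl 2-[3-(2-carboxy-4-chloro-5-methoxy-3-methylphenoxy)-4-oxohexan-2-ylidene]propanedioate (racemic, not isolated) | CCC(=O)C(Oc1cc(OC)c(Cl)c(C)c1C(=O)O)C(C)=C(C(=O)OC)C(=O)OC | intermediate
12 | 3-chloro-6-[2,4-dihydroxy-5-(methoxycarbonyl)-3,6-dimethylphenoxy]-4-methoxy-2-methylbenzoic acid | COC(=O)c1c(C)c(Oc2cc(OC)c(Cl)c(C)c2C(=O)O)c(O)c(C)c1O | intermediate
13 | benzyl 3-chloro-6-[2,4-dihydroxy-5-(methoxycarbonyl)-3,6-dimethylphenoxy]-4-methoxy-2-methylbenzoate | COC(=O)c1c(C)c(Oc2cc(OC)c(Cl)c(C)c2C(=O)OCc3ccccc3)c(O)c(C)c1O | intermediate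
14 | benzyl 3-chloro-6-[2,4-dihydroxy-5-(methoxycarbonyl)-3,6-dimethylphenoxy]-5-formyl-4-methoxy-2-methylbenzoate | COC(=O)c1c(C)c(Oc2c(C=O)c(OC)c(Cl)c(C)c2C(=O)OCc3ccccc3)c(O)c(C)c1O | intermediate
15 | 3-chloro-6-[2,4-dihydroxy-5-(methoxycarbonyl)-3,6-dimethylphenoxy]-5-formyl-4-hydroxy-2-methylbenzoic acid | COC(=O)c1c(C)c(Oc2c(C=O)c(O)c(Cl)c(C)c2C(=O)O)c(O)c(C)c1O | target

## Step count and weakest steps

Total: 10 steps. Longest linear sequence: 9 steps (steps 1 to 5 and 7 to 10, from orsellinic acid 1); step 6 is a one-step side branch.

**Step 7 (key step).** The most likely failures are these:
- conjugate addition through the ethyl-side enolate, which would lead to the regioisomeric arene;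
- slow addition to the crowded, enolisable acceptor 10;
- arrest after acylation on oxygen, giving a lactone instead of the arene.

The fallback separates the two bond formations. Acid 7 and malonate 10 would be condensed with t-BuOK in THF, without methanol, to give the lactone on purpose: methyl 5-(2-carboxy-4-chloro-5-methoxy-3-methylphenoxy)-6-ethyl-4-methyl-2-oxo-2H-pyran-3-carboxylate F1. This would be isolated and its regiochemistry checked. Heating F1 with Mg(OMe)2 in MeOH should open the lactone and re-close it through carbon by the same Dieckmann step, returning to the route at 12.

**Step 9.** The most likely failure is too little reactivity at the doubly flanked position, because TiCl4 bound to the neighbouring oxygens lowers their donor strength; long exposure may then erode the benzyl ester. The fallback sets out from 12 and uses the stronger directing power of a free phenol. BBr3 in CH2Cl2 at −78 to 0 °C should cleave the ring B methyl ether to give 3-chloro-6-[2,4-dihydroxy-5-(methoxycarbonyl)-3,6-dimethylphenoxy]-4-hydroxy-2-methylbenzoic acid F2. Ortho-formylation of F2 with MgCl2, Et3N and paraformaldehyde in MeCN can only occur next to the ring B hydroxyl and involves no acid-chloride-forming reagent. It rejoins the route at 15 and bypasses steps 8 to 10. Its own risk is attack of BBr3 on the ring A methyl ester, which is why it is not the main line.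

**Step 3.** The likely failure is loss of regiocontrol, with chlorine entering between the two oxygens, or over-chlorination. The fallback reverses the order. Diol 2 would be chlorinated first with SO2Cl2 in Et2O at 0 °C; in orsellinates the position para to the chelated hydroxyl is the established site. This gives tert-butyl 3-chloro-4,6-dihydroxy-2-methylbenzoate F3, and selective methylation of its non-chelated hydroxyl (MeI, K2CO3) returns to 4.

**Step 4.** The likely failure is slow O-alkylation of the hindered, hydrogen-bonded phenol, leaving time for base-induced self-condensation of the bromoketone or for cyclisation of the product's α-carbon onto the ester. The fallback avoids an enolisable ketone under base. Phenol 4 would open 1,2-epoxybutane at its terminal carbon (Cs2CO3, DMF, 80 °C) to give racemic tert-butyl 3-chloro-6-(2-hydroxybutoxy)-4-methoxy-2-methylbenzoate F4. Dess–Martin oxidation of F4 returns to 6.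

**Step 10.** The likely failure is incomplete cleavage of the benzyl ester at temperatures where the ring A methyl ester is safe, or loss of that hindered methyl ester on warming. The fallback separates the two deprotections. From 14, BCl3 at −78 °C only should give benzyl 3-chloro-6-[2,4-dihydroxy-5-(methoxycarbonyl)-3,6-dimethylphenoxy]-5-formyl-4-hydroxy-2-methylbenzoate F5 by the chelation-controlled demethylation alone. Hydrogenolysis of F5 (H2, Pd/C, EtOAc, rt), stopped after one equivalent of hydrogen to spare the aryl chloride and aldehyde, returns to 15.

## Further compounds

F1 | step 7 | methyl 5-(2-carboxy-4-chloro-5-methoxy-3-methylphenoxy)-6-ethyl-4-methyl-2-oxo-2H-pyran-3-carboxylate | CCC1=C(Oc2cc(OC)c(Cl)c(C)c2C(=O)O)C(C)=C(C(=O)OC)C(=O)O1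
F2 | step 9 | 3-chloro-6-[2,4-dihydroxy-5-(methoxycarbonyl)-3,6-dimethylphenoxy]-4-hydroxy-2-methylbenzoic acid | COC(=O)c1c(C)c(Oc2cc(O)c(Cl)c(C)c2C(=O)O)c(O)c(C)c1O
F3 | step 3 | tert-butyl 3-chloro-4,6-dihydroxy-2-methylbenzoate | Cc1c(Cl)c(O)cc(O)c1C(=O)OC(C)(C)C
F4 | step 4 | tert-butyl 3-chloro-6-(2-hydroxybutoxy)-4-methoxy-2-methylbenzoate (racemic) | CCC(O)COc1cc(OC)c(Cl)c(C)c1C(=O)OC(C)(C)C
F5 | step 10 | benzyl 3-chloro-6-[2,4-dihydroxy-5-(methoxycarbonyl)-3,6-dimethylphenoxy]-5-formyl-4-hydroxy-2-methylbenzoate | COC(=O)c1c(C)c(Oc2c(C=O)c(O)c(Cl)c(C)c2C(=O)OCc3ccccc3)c(O)c(C)c1O
A1 | alternative 1 | methyl 3-hydroxy-4,6-dimethoxy-2,5-dimethylbenzoate | COC(=O)c1c(C)c(O)c(OC)c(C)c1OC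
A2 | alternative 1 | tert-butyl 3-[2,4-dimethoxy-5-(methoxycarbonyl)-3,6-dimethylphenoxy]prop-2-ynoate | COC(=O)c1c(C)c(OC#CC(=O)OC(C)(C)C)c(OC)c(C)c1OC
A3 | alternative 1 | 4-methoxy-6-methyl-2H-pyran-2-one | COC1=CC(=O)OC(C)=C1
A4 | alternative 1 | methyl 3-[2-(tert-butoxycarbonyl)-5-methoxy-3-methylphenoxy]-4,6-dimethoxy-2,5-dimethylbenzoate | COC(=O)c1c(C)c(Oc2cc(OC)cc(C)c2C(=O)OC(C)(C)C)c(OC)c(C)c1OC
A5 | alternative 2 | methyl 4-(but-2-ynoyloxy)-3-[(3-chloro-4-methoxy-2-oxo-2H-pyran-6-yl)oxy]-6-methoxy-2,5-dimethylbenzoate | COC(=O)c1c(C)c(OC2=CC(OC)=C(Cl)C(=O)O2)c(OC(=O)C#CC)c(C)c1OC
A6 | alternative 2 | methyl 2-chloro-3,8-dimethoxy-1,6,9-trimethyl-11-oxo-11H-dibenzo[b,e][1,4]dioxepine-7-carboxylate | COC(=O)c1c(C)c2Oc3cc(OC)c(Cl)c(C)c3C(=O)Oc2c(C)c1OC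
A7 | alternative 3 | tert-butyl (4E)-5-chloro-2-diazo-4-methyl-3-oxopent-4-enoate | Cl/C=C(\C)C(=O)C(=[N+]=[N-])C(=O)OC(C)(C)C
A8 | alternative 3 | methyl 3-(ethynyloxy)-4,6-dimethoxy-2,5-dimethylbenzoate | COC(=O)c1c(C)c(OC#C)c(OC)c(C)c1OC
A9 | alternative 3 | methyl 3-[2-(tert-butoxycarbonyl)-4-chloro-5-hydroxy-3-methylphenoxy]-4,6-dimethoxy-2,5-dimethylbenzoate | COC(=O)c1c(C)c(Oc2cc(O)c(Cl)c(C)c2C(=O)OC(C)(C)C)c(OC)c(C)c1OC
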